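**Retrosynthetic overview**
1. The target is the chain A–CH2–B–CH2–C–CH2–D–CH2–E. Rings A and E are butyrylfilicinic acid; rings B, C and D are phlorobutyrophenone. The chain is mirror-symmetric, so it is cut outwards from ring C in both directions.
2. Last disconnection: the two outer bridges give the free trimer B–C–D plus two Mannich bases of ring A (methylidene-trione capping).
3. Key disconnection: the two inner bridges give ring C as an O-methylated bis(benzylic methyl carbonate) plus two unprotected phlorobutyrophenones. They are joined by palladium-catalysed benzylic substitution at the arene C–H.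
4. No carbocycle is built. All five rings are resorcinol rings, and the third oxygen comes from iridium-catalysed C–H borylation/oxidation. Rings A and E arise from ring B material by dearomatising gem-dimethylation.
5. Order: the B/D unit and the C unit are made in parallel, the A/E unit is made from the B unit, then B–C–D is assembled, then A–B–C–D–E.

Assumption: the SMILES holds no stereocentre and no stereogenic double bond. The target is therefore achiral, and no step has to set or protect a configuration. The enol rings are drawn in the tautomer of the given SMILES.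

**Branch 1: rings B/D and A/E**

Step 1
Reactants: 1 resorcinol (benzene-1,3-diol)
Product: 2 1,3-bis(tert-butyldimethylsilyloxy)benzene
Conditions: TBSCl (2.3 equiv), imidazole (5 equiv), DMF, rt
Reagents that add atoms: tert-butyldimethylsilyl chloride, CC(C)(C)[Si](C)(C)Cl
Why: Standard imidazole-promoted O-silylation; the bulky silyl ethers mask the acidic OH groups for the borylation, shield the ortho positions and come off later under neutral fluoride conditions.

Step 2
Reactants: 2 1,3-bis(tert-butyldimethylsilyloxy)benzene
Product: 4 3,5-bis(tert-butyldimethylsilyloxy)phenol, via aryl pinacol boronate 3 (not isolated)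
Conditions: [Ir(OMe)(cod)]2 (1.5 mol %), dtbpy (3 mol %), B2pin2 (1.0 equiv), cyclohexane, 80 °C; then KHSO5 (Oxone), acetone/H2O, rt, 10 min
Reagents that add atoms: bis(pinacolato)diboron, CC1(C)OB(OC1(C)C)B1OC(C)(C)C(C)(C)O1 (boryl group of 3); potassium peroxymonosulfate KHSO5, [K+].[O-]S(=O)(=O)OO (phenol oxygen of 4)
Why: Sterically governed iridium-catalysed aromatic C–H borylation (Hartwig–Miyaura type) reaches only C5, the one C–H without an ortho substituent, and oxidation of the C–B bond in the same flask gives the phenol at that position.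

Step 3
Reactants: 4 3,5-bis(tert-butyldimethylsilyloxy)phenol
Product: 5 phloroglucinol (benzene-1,3,5-triol)
Conditions: KHF2 (4 equiv), MeOH, rt
Reagents that add atoms: none
Why: Fluoride-induced cleavage of phenolic silyl ethers, driven by the Si–F bond, frees the very nucleophilic triol under near-neutral conditions with no electrophile present.

Step 4
Reactants: 5 phloroglucinol; 6 butanoyl chloride (1.0 equiv)
Product: 7 1-(2,4,6-trihydroxyphenyl)butan-1-one (phlorobutyrophenone)
Conditions: AlCl3 (4 equiv), CH2Cl2/PhNO2, 0 to 45 °C; aq HCl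
Reagents that add atoms: butanoyl chloride 6, CCCC(=O)Cl
Why: Friedel–Crafts acylation; the first acyl group, chelated to aluminium, deactivates the ring, so one equivalent of 6 stops at the mono-ketone.

Step 5
Reactants: 7 phlorobutyrophenone; 8 iodomethane (2.3 equiv)
Product: 10 2-butanoyl-3,5-dihydroxy-4,4-dimethylcyclohexa-2,5-dien-1-one (butyrylfilicinic acid), via 3-methylphlorobutyrophenone 9 (not isolated)
Conditions: NaOMe (4 equiv), MeI, MeOH, 0 °C to rt; aq HCl; chromatography
Reagents that add atoms: iodomethane 8, CI
Why: Dearomatising C-methylation of the polyphenolate in a protic solvent (the classical entry to acylfilicinic acids); the first methyl group makes C3 the most nucleophilic carbon, so the second MeI adds there and the ring is trapped as the stable vinylogous acid.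

Step 6
Reactants: 10 butyrylfilicinic acid; 11 N,N,N',N'-tetramethylmethanediamine (1.1 equiv)
Product: 12 2-butanoyl-6-[(dimethylamino)methyl]-3,5-dihydroxy-4,4-dimethylcyclohexa-2,5-dien-1-one (ring A Mannich base)
Conditions: CH2(NMe2)2, CH2Cl2, 0 °C to rt; precipitation with Et2O
Reagents that add atoms: N,N,N',N'-tetramethylmethanediamine 11, CN(C)CN(C)C
Why: Mannich aminomethylation; the acidic enol (pKa about 5) protonates the aminal, which collapses to CH2=NMe2+, this is taken up by C6, the only free nucleophilic ring carbon, and the zwitterionic product precipitates before it can go on to the methylene-bis dimer.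

**Branch 2: ring C**

Step 7
Reactants: 1 resorcinol; 8 iodomethane (2.5 equiv)
Product: 13 1,3-dimethoxybenzene
Conditions: MeI, K2CO3, acetone, reflux
Reagents that add atoms: iodomethane 8, CI
Why: Williamson O-methylation; methyl ethers are small enough for a hexasubstituted ring, survive the Lewis acids of steps 10 and 11, and stay on ring C up to the trimer.

Step 8
Reactants: 13 1,3-dimethoxybenzene
Product: 15 3,5-dimethoxyphenol, via aryl pinacol boronate 14 (not isolated)
Conditions: [Ir(OMe)(cod)]2 (1.5 mol %), dtbpy (3 mol %), B2pin2 (1.0 equiv), cyclohexane, 80 °C; then KHSO5 (Oxone), acetone/H2O, rt, 10 min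
Reagents that add atoms: bis(pinacolato)diboron, CC1(C)OB(OC1(C)C)B1OC(C)(C)C(C)(C)O1 (boryl group of 14); potassium peroxymonosulfate KHSO5, [K+].[O-]S(=O)(=O)OO (phenol oxygen of 15)
Why: The same iridium-catalysed C–H borylation/oxidation sequence; C5 is the only sterically open C–H of a 1,3-disubstituted benzene.

Step 9
Reactants: 15 3,5-dimethoxyphenol; 8 iodomethane (1.3 equiv)
Product: 16 1,3,5-trimethoxybenzene
Conditions: MeI, K2CO3, acetone, reflux
Reagents that add atoms: iodomethane 8, CI
Why: Williamson O-methylation of a single phenol; with two oxygens already capped, C-methylation does not compete.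

Step 10
Reactants: 16 1,3,5-trimethoxybenzene; 6 butanoyl chloride (1.05 equiv)
Product: 17 1-(2,4,6-trimethoxyphenyl)butan-1-one
Conditions: SnCl4 (1.1 equiv), CH2Cl2, −10 to 0 °C
Reagents that add atoms: butanoyl chloride 6, CCCC(=O)Cl
Why: Friedel–Crafts acylation of a highly activated arene; the mild Lewis acid at low temperature avoids cleavage of the ortho methyl ethers, and the ketone stops a second acylation.

Step 11
Reactants: 17 1-(2,4,6-trimethoxyphenyl)butan-1-one; 18 chloromethyl methyl ether (6 equiv)
Product: 19 1-[3,5-bis(chloromethyl)-2,4,6-trimethoxyphenyl]butan-1-one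
Conditions: MOMCl, ZnCl2 (20 mol %), CH2Cl2, 0 °C to rt
Reagents that add atoms: chloromethyl methyl ether 18, COCCl
Why: Blanc-type chloromethylation (electrophilic aromatic substitution); both remaining ring carbons lie between two methoxy groups and stay activated after the first substitution, while excess reagent and weak acidity suppress diarylmethane formation and ipso-deacylation.

Step 12
Reactants: 19 1-[3,5-bis(chloromethyl)-2,4,6-trimethoxyphenyl]butan-1-one
Product: 20 bis(methyl carbonate) of 1-[3,5-bis(hydroxymethyl)-2,4,6-trimethoxyphenyl]butan-1-one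
Conditions: MeOH (6 equiv), CO2 (1 atm), Cs2CO3 (4 equiv), Bu4NI, DMF, rt
Reagents that add atoms: methanol, CO; carbon dioxide, O=C=O
Why: Three-component mixed-carbonate synthesis; the methyl carbonate anion formed from MeOH, CO2 and Cs2CO3 displaces the benzylic chloride (iodide-assisted SN2) faster than methoxide can form the ether.

**Assembly**

Step 13
Reactants: 20 ring C bis(methyl carbonate) (1 equiv, added over 4 h); 7 phlorobutyrophenone (6 equiv, excess recovered)
Product: 22 1-[3,5-bis[(3-butanoyl-2,4,6-trihydroxyphenyl)methyl]-2,4,6-trimethoxyphenyl]butan-1-one (trimer B–C–D, ring C as trimethyl ether), via mono-benzylated carbonate 21 (not isolated)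
Conditions: Pd2(dba)3·CHCl3 (2.5 mol %), DPEphos (6 mol %), t-AmOH/THF 1:1, 60 °C, no added base
Reagents that add atoms: none
Why: Proposed new method: zerovalent palladium ionises each electron-rich benzylic methyl carbonate to a cationic η3-benzylpalladium complex, and loss of CO2 releases methoxide, which deprotonates the acidic phenol 7 (pKa about 8); the soft ambident phloroglucinolate, with its oxygens hydrogen-bonded by the protic co-solvent, attacks the benzylic terminus through C3 and the dienone re-aromatises by tautomerisation; any O-benzyl ether is re-ionised because the acylphloroglucinolate is a good leaving group, so the C–C product is the thermodynamic sink, and excess 7 ensures one benzylation per nucleophile; the closest known reaction types are the Tsuji–Trost-type benzylic substitution of benzyl carbonates by malonates, by phenols (at oxygen) and by indoles (at C3) and the palladium-catalysed C-allylation of acylphloroglucinols, but a C-selective benzylation of an unprotected acylphloroglucinol, run twice on a hexasubstituted bis-electrophile, has not been shown.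

Step 14
Reactants: 22 trimer trimethyl ether
Product: 23 1-[3,5-bis[(3-butanoyl-2,4,6-trihydroxyphenyl)methyl]-2,4,6-trihydroxyphenyl]butan-1-one (free trimer B–C–D)
Conditions: BBr3 (12 equiv), CH2Cl2, −78 °C to rt; H2O
Reagents that add atoms: none
Why: Lewis-acid aryl methyl ether cleavage; two OMe groups are chelation-activated by the ketone, the third is twisted out of conjugation and therefore basic, and ArCH2Ar bridges of polyalkoxyarenes are known to survive BBr3.

Step 15
Reactants: 23 free trimer B–C–D; 12 ring A Mannich base (2.2 equiv)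
Product: 26 CNP0188003.0 (pentamer A–CH2–B–CH2–C–CH2–D–CH2–E), via methylidene trione 24 (not isolated), via mono-capped tetramer 25 (not isolated)
Conditions: AcOH (10 equiv), 1,4-dioxane, 45 °C, N2; Sephadex LH-20, then crystallisation
Reagents that add atoms: none
Why: Mannich-base exchange (elimination, then Michael-type Friedel–Crafts addition); zwitterion 12 loses Me2NH to give the strongly electrophilic methylidene trione 24, which is trapped by the single free aromatic carbon of each outer ring, and the acetic acid buffer binds the amine so that base-induced bridge scrambling is suppressed.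

**Compound list**
1 | resorcinol | Oc1cccc(O)c1 | starting material
2 | 1,3-bis(tert-butyldimethylsilyloxy)benzene | CC(C)(C)[Si](C)(C)Oc1cccc(O[Si](C)(C)C(C)(C)C)c1 | intermediate
3 | 2-[3,5-bis(tert-butyldimethylsilyloxy)phenyl]-4,4,5,5-tetramethyl-1,3,2-dioxaborolane | CC(C)(C)[Si](C)(C)Oc1cc(O[Si](C)(C)C(C)(C)C)cc(B2OC(C)(C)C(C)(C)O2)c1 | intermediate
4 | 3,5-bis(tert-butyldimethylsilyloxy)phenol | CC(C)(C)[Si](C)(C)Oc1cc(O)cc(O[Si](C)(C)C(C)(C)C)c1 | intermediate
5 | phloroglucinol | Oc1cc(O)cc(O)c1 | intermediate
6 | butanoyl chloride | CCCC(=O)Cl | starting material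
7 | 1-(2,4,6-trihydroxyphenyl)butan-1-one (phlorobutyrophenone) | CCCC(=O)c1c(O)cc(O)cc1O | intermediate
8 | iodomethane | CI | starting material
9 | 1-(2,4,6-trihydroxy-3-methylphenyl)butan-1-one | CCCC(=O)c1c(O)cc(O)c(C)c1O | intermediate
10 | 2-butanoyl-3,5-dihydroxy-4,4-dimethylcyclohexa-2,5-dien-1-one (butyrylfilicinic acid) | CCCC(=O)C1=C(O)C(C)(C)C(O)=CC1=O | intermediate
11 | N,N,N',N'-tetramethylmethanediamine | CN(C)CN(C)C | starting material
12 | 2-butanoyl-6-[(dimethylamino)methyl]-3,5-dihydroxy-4,4-dimethylcyclohexa-2,5-dien-1-one | CCCC(=O)C1=C(O)C(C)(C)C(O)=C(CN(C)C)C1=O | intermediate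
13 | 1,3-dimethoxybenzene | COc1cccc(OC)c1 | intermediate
14 | 2-(3,5-dimethoxyphenyl)-4,4,5,5-tetramethyl-1,3,2-dioxaborolane | COc1cc(OC)cc(B2OC(C)(C)C(C)(C)O2)c1 | intermediate
15 | 3,5-dimethoxyphenol | COc1cc(O)cc(OC)c1 | intermediate
16 | 1,3,5-trimethoxybenzene | COc1cc(OC)cc(OC)c1 | intermediate
17 | 1-(2,4,6-trimethoxyphenyl)butan-1-one | CCCC(=O)c1c(OC)cc(OC)cc1OC | intermediate
18 | chloromethyl methyl ether | COCCl | starting material
19 | 1-[3,5-bis(chloromethyl)-2,4,6-trimethoxyphenyl]butan-1-one | CCCC(=O)c1c(OC)c(CCl)c(OC)c(CCl)c1OC | intermediate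
20 | bis(methyl carbonate) of 1-[3,5-bis(hydroxymethyl)-2,4,6-trimethoxyphenyl]butan-1-one | CCCC(=O)c1c(OC)c(COC(=O)OC)c(OC)c(COC(=O)OC)c1OC | intermediate
21 | [3-butanoyl-5-[(3-butanoyl-2,4,6-trihydroxyphenyl)methyl]-2,4,6-trimethoxyphenyl]methyl methyl carbonate | CCCC(=O)c1c(OC)c(COC(=O)OC)c(OC)c(Cc2c(O)cc(O)c(C(=O)CCC)c2O)c1OC | intermediate
22 | 1-[3,5-bis[(3-butanoyl-2,4,6-trihydroxyphenyl)methyl]-2,4,6-trimethoxyphenyl]butan-1-one | CCCC(=O)c1c(OC)c(Cc2c(O)cc(O)c(C(=O)CCC)c2O)c(OC)c(Cc2c(O)cc(O)c(C(=O)CCC)c2O)c1OC | intermediate
23 | 1-[3,5-bis[(3-butanoyl-2,4,6-trihydroxyphenyl)methyl]-2,4,6-trihydroxyphenyl]butan-1-one | CCCC(=O)c1c(O)c(Cc2c(O)cc(O)c(C(=O)CCC)c2O)c(O)c(Cc2c(O)cc(O)c(C(=O)CCC)c2O)c1O | intermediate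
24 | 2-butanoyl-3-hydroxy-4,4-dimethyl-6-methylidenecyclohex-2-ene-1,5-dione | CCCC(=O)C1=C(O)C(C)(C)C(=O)C(=C)C1=O | intermediate
25 | tetramer A–CH2–B–CH2–C–CH2–D: trimer 23 carrying one butyrylfilicinic acid unit through CH2 on the free carbon of one outer ring | CCCC(=O)C1=C(O)C(C)(C)C(O)=C(Cc2c(O)c(Cc3c(O)c(Cc4c(O)cc(O)c(C(=O)CCC)c4O)c(O)c(C(=O)CCC)c3O)c(O)c(C(=O)CCC)c2O)C1=O | intermediate
26 | CNP0188003.0, pentamer A–CH2–B–CH2–C–CH2–D–CH2–E (achiral) | CCCC(=O)C1=C(O)C(C)(C)C(O)=C(Cc2c(O)c(Cc3c(O)c(Cc4c(O)c(CC5=C(O)C(C)(C)C(O)=C(C(=O)CCC)C5=O)c(O)c(C(=O)CCC)c4O)c(O)c(C(=O)CCC)c3O)c(O)c(C(=O)CCC)c2O)C1=O | target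

**Totals**
Total step count: 15.
Longest linear sequence: 9 steps (7, 8, 9, 10, 11, 12, 13, 14, 15). The other paths, 1–6 then 15 and 1–4 then 13–15, each have 7 steps.

**Steps most likely to fail**

Step 13 (the new reaction). The risks are slow ionisation of a benzylic carbonate with two ortho substituents, O-benzylation that does not revert, and oligomers from double reaction of 7. The fallback uses known chemistry and needs neither palladium nor protecting groups. It sets out from 7. Both free ring carbons are aminomethylated with CH2(NMe2)2 (2.2 equiv, CH2Cl2) to give the bis-Mannich base 1-[3,5-bis[(dimethylamino)methyl]-2,4,6-trihydroxyphenyl]butan-1-one F1. This is then heated with a large excess of 7 (8 equiv) in AcOH/dioxane. Loss of Me2NH gives ortho-quinone methides, which are trapped at C3 of 7; this is the classical Mannich-base route to methylene-bridged phloroglucinols. The fallback comes back to the route at the free trimer 23, and 22 and step 14 are no longer needed.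

Step 11. The risks are diarylmethane formation, ipso-attack with loss of the butanoyl group, and incomplete second substitution. The fallback replaces electrophilic C1 transfer by halogenation and cross-coupling. It sets out from 17. Ring dibromination with NBS (2.1 equiv, MeCN, 0 °C) gives 1-(3,5-dibromo-2,4,6-trimethoxyphenyl)butan-1-one F2. A double Suzuki–Miyaura hydroxymethylation (K[AcOCH2BF3], Pd(dba)2/RuPhos, Na2CO3, dioxane/H2O, 100 °C) gives 1-[3,5-bis(hydroxymethyl)-2,4,6-trimethoxyphenyl]butan-1-one F3. Treatment with ClCO2Me/pyridine comes back to the route at 20, and 19 and step 12 are no longer needed.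

Step 15. The risks are scrambling of the inner bridges of the free trimer (rottlerone-type fragmentation), self-capture of 24 to give the A–CH2–A dimer, and incomplete second capping. The fallback changes the order of events so that the inner bridges stay locked. It sets out from 22. While ring C is still a trimethyl ether it cannot form a quinone methide, so neither inner bridge can open. Capping 22 with 12 by the same Mannich-base exchange gives the pentamer with ring C as its 2,4,6-tri-O-methyl ether F4. BBr3 (CH2Cl2, −78 °C to 0 °C) then removes the three methyl groups and comes back to the route at the target 26.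

**Further compounds**
F1 | step 13 | 1-[3,5-bis[(dimethylamino)methyl]-2,4,6-trihydroxyphenyl]butan-1-one | CCCC(=O)c1c(O)c(CN(C)C)c(O)c(CN(C)C)c1O
F2 | step 11 | 1-(3,5-dibromo-2,4,6-trimethoxyphenyl)butan-1-one | CCCC(=O)c1c(OC)c(Br)c(OC)c(Br)c1OC
F3 | step 11 | 1-[3,5-bis(hydroxymethyl)-2,4,6-trimethoxyphenyl]butan-1-one | CCCC(=O)c1c(OC)c(CO)c(OC)c(CO)c1OC
F4 | step 15 | pentamer A–CH2–B–CH2–C–CH2–D–CH2–E with ring C as 2,4,6-tri-O-methyl ether | CCCC(=O)C1=C(O)C(C)(C)C(O)=C(Cc2c(O)c(Cc3c(OC)c(Cc4c(O)c(CC5=C(O)C(C)(C)C(O)=C(C(=O)CCC)C5=O)c(O)c(C(=O)CCC)c4O)c(OC)c(C(=O)CCC)c3OC)c(O)c(C(=O)CCC)c2O)C1=O
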